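Locants: tetralin C1–C8a (ring A is the fused arene, ring B the carbocycle), ring C is the aryl on C1, ring D the terminal guaiacyl, Ca the carbinol carbon, Cb the ether carbon. The target is the all-trans (1S,2S,3R)-tetralin with an erythro (Ca S, Cb R) side chain.
Cuts, in retrosynthetic order: both O–benzyl bonds, Ca–ring D, the C3 methyl back to an exocyclic methylene, C1–C8a together with C1–C2, and last the Cb–O(ring C) ether bond.
Enabling feature: C1 is a methine bonded to three carbons (the ipso carbon of ring C, C2 and C8a). The ether oxygen para to it on ring C stabilises a cation at C1, and C8a lies para to the C6 methoxy group of ring A, so a single ring C aldehyde carbon can accept C2 first and C8a second.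
Forward: rings A, C and D are bought as arenes. A ring A allylboronate (steps 1–7) and a ring C aldehyde already carrying the lactate arm (step 8) are joined in step 9, where ring B, the only ring made, closes. Ring D is added in step 13.
Stereochemistry: Cb comes from ethyl (S)-lactate by inversion, C2 from a chiral phosphoric acid plus the boronate geometry, C1 from C2 (trans closure), C3 from the ring (equatorial methyl by hydrogen-atom transfer), and Ca from Cb (Felkin–Anh).

Key step: step 9

Assumption: the sense of induction is carried over from the parent allyl and crotyl pinacolboronates, where the (R)-configured phosphoric acid directs attack to the Re face of aryl aldehydes. The (S)-acid is therefore chosen, and its antipode would be used should the β-benzyl boronate behave otherwise.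

Step 1
Reactants: 1 4-benzyloxy-3-methoxybenzaldehyde (O-benzylvanillin)
Product: 2 (4-benzyloxy-3-methoxyphenyl)methanol
Conditions: NaBH4, MeOH, 0 °C
Reagents that add atoms: none
Why: Borohydride reduction of an aryl aldehyde is fast and leaves the aryl ethers untouched.

Step 2
Reactants: 2 (4-benzyloxy-3-methoxyphenyl)methanol
Product: 3 4-benzyloxy-3-methoxybenzyl bromide
Conditions: PBr3, Et2O, 0 °C
Reagents that add atoms: phosphorus tribromide, BrP(Br)Br
Why: Bromination of a benzylic alcohol with PBr3 (SN2 displacement on the phosphite ester) is routine for this electron-rich system at 0 °C, and the bromide is used promptly.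

Step 3
Reactants: 3 4-benzyloxy-3-methoxybenzyl bromide, 4 ethyl (triphenylphosphoranylidene)acetate (2 equiv)
Product: 6 ethyl 3-(4-benzyloxy-3-methoxyphenyl)-2-(triphenylphosphoranylidene)propanoate, via alkylated phosphonium bromide 5 (not isolated)
Conditions: EtOAc, reflux; filtration
Reagents that add atoms: none
Why: C-alkylation of an ester-stabilised ylide by a reactive benzylic bromide is followed by transylidation, in which the second equivalent of 4 deprotonates salt 5 and leaves the mixture as its own insoluble phosphonium bromide.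

Step 4
Reactants: 6 ethyl 3-(4-benzyloxy-3-methoxyphenyl)-2-(triphenylphosphoranylidene)propanoate, 7 acetaldehyde
Product: 8 ethyl (E)-2-(4-benzyloxy-3-methoxybenzyl)but-2-enoate
Conditions: MeCHO (excess), CH2Cl2, sealed tube, 40 °C
Reagents that add atoms: none
Why: Wittig olefination with an α-branched ester-stabilised ylide should place the incoming methyl group trans to the ester and so give the E-alkene, any Z-isomer being removable by chromatography at this stage.

Step 5
Reactants: 8 ethyl (E)-2-(4-benzyloxy-3-methoxybenzyl)but-2-enoate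
Product: 9 (E)-2-(4-benzyloxy-3-methoxybenzyl)but-2-en-1-ol
Conditions: i-Bu2AlH (2.2 equiv), CH2Cl2, −78 → 0 °C; aq. potassium sodium tartrate
Reagents that add atoms: none
Why: 1,2-Reduction of an α,β-unsaturated ester with i-Bu2AlH gives the allylic alcohol without touching the alkene geometry or the benzyl ether.

Step 6
Reactants: 9 (E)-2-(4-benzyloxy-3-methoxybenzyl)but-2-en-1-ol
Product: 10 (E)-2-(4-benzyloxy-3-methoxybenzyl)but-2-en-1-yl acetate
Conditions: Ac2O, Et3N, DMAP (cat.), CH2Cl2, 0 °C → rt
Reagents that add atoms: acetic anhydride, CC(=O)OC(C)=O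
Why: DMAP-catalysed acetylation of a primary allylic alcohol installs the leaving group needed for π-allyl formation.

Step 7
Reactants: 10 (E)-2-(4-benzyloxy-3-methoxybenzyl)but-2-en-1-yl acetate, 11 bis(pinacolato)diboron
Product: 12 (Z)-2-[2-(4-benzyloxy-3-methoxybenzyl)but-2-en-1-yl]-4,4,5,5-tetramethyl-1,3,2-dioxaborolane (methyl trans to the CH2B group)
Conditions: Pd(dba)2 (5 mol %), DMSO, 50 °C
Reagents that add atoms: none
Why: In this palladium-catalysed borylation of an allylic acetate, zerovalent palladium ionises 10 to the π-allyl complex whose methyl group is syn, the acetate ligand activates 11 for transmetalation, and reductive elimination at the unsubstituted terminus should deliver the primary boronate with the methyl group still trans to the boron-bearing carbon.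

Step 8
Reactants: 13 vanillin, 14 ethyl (S)-lactate
Product: 15 ethyl (R)-2-(4-formyl-2-methoxyphenoxy)propanoate
Conditions: PPh3, DIAD, THF, 0 °C → rt
Reagents that add atoms: none
Why: In this Mitsunobu etherification the acidic phenol of 13 displaces the activated secondary hydroxyl of 14 by SN2 with clean inversion and so sets Cb as R.

Step 9
Reactants: 15 ethyl (R)-2-(4-formyl-2-methoxyphenoxy)propanoate, 12 (Z)-2-[2-(4-benzyloxy-3-methoxybenzyl)but-2-en-1-yl]-4,4,5,5-tetramethyl-1,3,2-dioxaborolane (1.1 equiv)
Product: 18 ethyl (R)-2-{4-[(1S,2R)-7-benzyloxy-6-methoxy-2-methyl-3-methylidene-1,2,3,4-tetrahydronaphthalen-1-yl]-2-methoxyphenoxy}propanoate, via homoallylic pinacol borate 16 (not isolated), via C1 benzylic cation 17 (not isolated)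
Conditions: (S)-3,3'-bis(2,4,6-triisopropylphenyl)-1,1'-binaphthyl-2,2'-diyl hydrogen phosphate (5 mol %), toluene, −30 °C; then Bi(OTf)3 (10 mol %), MeNO2 co-solvent, −30 → 0 °C; Et3N quench
Reagents that add atoms: none
Why: Proposed new method: the phosphoric acid hydrogen-bonds to a pinacol oxygen of 12 and to the formyl hydrogen of 15, so that the γ-carbon (the future C2) attacks the Si face of the aldehyde through a closed six-membered chair (closest known reaction type: chiral-phosphoric-acid-catalysed crotylboration of aryl aldehydes with pinacol boronates), giving the anti borate 16 with C2 fixed by the catalyst together with the alkene geometry of 12. Bi(OTf)3 then ionises the benzylic C1–OBpin bond to cation 17, which the para ether oxygen of ring C stabilises, and C8a of ring A attacks it (closest known reaction type: cationic cyclisation of 1,4-diarylbutan-1-ols to trans-1-aryltetralins); only the coupling of the two events in one flask on a β-benzyl boronate is new. Ring B closes as a six-membered ring, 6-exo-trig at the cationic carbon with the C4a–C8a bond of ring A endocyclic. The carbinol configuration is erased in 17 and C1 is rebuilt under the control of C2, because the chair-like transition state with ring C and the C2 methyl both pseudo-equatorial leads to the 1,2-trans product. Closure para and not ortho to the ring A methoxy group follows from the crowding of the position between that methoxy group and the benzylic chain, and an alkyl aryl ether on ring C is preferred to a silyl ether because it is the better donor and cannot be lost to the acid. The step also needs the cation to be trapped faster than it loses the C2 proton and the 1,1-disubstituted alkene to stay exocyclic, which the strongly activated ring A, the slight excess of 12 (no aldehyde left for oxonia-Cope scrambling), the low temperature and the amine quench should secure.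

Step 10
Reactants: 18 ethyl (R)-2-{4-[(1S,2R)-7-benzyloxy-6-methoxy-2-methyl-3-methylidene-1,2,3,4-tetrahydronaphthalen-1-yl]-2-methoxyphenoxy}propanoate
Product: 19 ethyl (R)-2-{4-[(1S,2S,3R)-7-benzyloxy-6-methoxy-2,3-dimethyl-1,2,3,4-tetrahydronaphthalen-1-yl]-2-methoxyphenoxy}propanoate
Conditions: Mn(dpm)3 (dpm = dipivaloylmethanate, 10 mol %), PhSiH3, t-BuOOH, i-PrOH, rt
Reagents that add atoms: none
Why: In this metal-hydride hydrogen-atom-transfer hydrogenation a manganese hydride adds hydrogen to the CH2 terminus and the tertiary C3 radical should accept the second hydrogen on its axial face, so that the new methyl group becomes equatorial and trans to the C2 methyl (3R), while the benzyl ether, which a palladium hydrogenation would cleave, survives.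

Step 11
Reactants: 19 ethyl (R)-2-{4-[(1S,2S,3R)-7-benzyloxy-6-methoxy-2,3-dimethyl-1,2,3,4-tetrahydronaphthalen-1-yl]-2-methoxyphenoxy}propanoate
Product: 20 (R)-2-{4-[(1S,2S,3R)-7-benzyloxy-6-methoxy-2,3-dimethyl-1,2,3,4-tetrahydronaphthalen-1-yl]-2-methoxyphenoxy}propanal
Conditions: i-Bu2AlH (1.1 equiv), CH2Cl2, −78 °C; aq. potassium sodium tartrate
Reagents that add atoms: none
Why: In this partial reduction of an ester with i-Bu2AlH the aluminium hemiacetal, stabilised by the α-oxygen, persists at −78 °C and releases the aldehyde only on work-up, the crude product being used at once to protect Cb from epimerisation.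

Step 12
Reactants: 21 4-bromo-2-methoxyphenol
Product: 22 1-benzyloxy-4-bromo-2-methoxybenzene
Conditions: BnBr, K2CO3, DMF, rt
Reagents that add atoms: benzyl bromide, BrCc1ccccc1
Why: Williamson ether synthesis on a phenol with a reactive benzylic halide is reliable.

Step 13
Reactants: 20 (R)-2-{4-[(1S,2S,3R)-7-benzyloxy-6-methoxy-2,3-dimethyl-1,2,3,4-tetrahydronaphthalen-1-yl]-2-methoxyphenoxy}propanal, 22 1-benzyloxy-4-bromo-2-methoxybenzene
Product: 25 (1S,2R)-1-(4-benzyloxy-3-methoxyphenyl)-2-{4-[(1S,2S,3R)-7-benzyloxy-6-methoxy-2,3-dimethyl-1,2,3,4-tetrahydronaphthalen-1-yl]-2-methoxyphenoxy}propan-1-ol, via aryllithium 23 (not isolated), via aryltitanium triisopropoxide 24 (not isolated)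
Conditions: 22, n-BuLi, THF, −78 °C; ClTi(Oi-Pr)3, −78 → −40 °C; 20, −78 → −20 °C; aq. NH4Cl
Reagents that add atoms: none
Why: Bromine–lithium exchange and transmetalation give a weakly Lewis acidic aryltitanium reagent that cannot chelate, so the carbonyl addition should follow the polar Felkin–Anh model (the aryl group attacks anti to the Cb–O bond and past the Cb hydrogen), which sets Ca as S and gives the erythro alcohol.

Step 14
Reactants: 25 (1S,2R)-1-(4-benzyloxy-3-methoxyphenyl)-2-{4-[(1S,2S,3R)-7-benzyloxy-6-methoxy-2,3-dimethyl-1,2,3,4-tetrahydronaphthalen-1-yl]-2-methoxyphenoxy}propan-1-ol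
Product: 26 (1S,2R)-1-(4-hydroxy-3-methoxyphenyl)-2-{4-[(1S,2S,3R)-7-hydroxy-6-methoxy-2,3-dimethyl-1,2,3,4-tetrahydronaphthalen-1-yl]-2-methoxyphenoxy}propan-1-ol (CID53359464)
Conditions: H2 (1 atm), Pd/C, EtOAc–EtOH, rt
Reagents that add atoms: none
Why: Catalytic hydrogenolysis of the two benzyl aryl ethers under neutral conditions is much faster than cleavage of the secondary benzylic C–OH bond and touches no stereocentre.

Compound list
1 | 4-benzyloxy-3-methoxybenzaldehyde | COc1cc(C=O)ccc1OCc1ccccc1 | starting material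
2 | (4-benzyloxy-3-methoxyphenyl)methanol | COc1cc(CO)ccc1OCc1ccccc1 | intermediate
3 | 4-benzyloxy-3-methoxybenzyl bromide | COc1cc(CBr)ccc1OCc1ccccc1 | intermediate
4 | ethyl (triphenylphosphoranylidene)acetate | CCOC(=O)C=P(c1ccccc1)(c1ccccc1)c1ccccc1 | starting material
5 | [3-(4-benzyloxy-3-methoxyphenyl)-1-ethoxy-1-oxopropan-2-yl]triphenylphosphonium bromide (not isolated) | CCOC(=O)C(Cc1ccc(OCc2ccccc2)c(OC)c1)[P+](c1ccccc1)(c1ccccc1)c1ccccc1.[Br-] | intermediate
6 | ethyl 3-(4-benzyloxy-3-methoxyphenyl)-2-(triphenylphosphoranylidene)propanoate | CCOC(=O)C(Cc1ccc(OCc2ccccc2)c(OC)c1)=P(c1ccccc1)(c1ccccc1)c1ccccc1 | intermediate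
7 | acetaldehyde | CC=O | starting material
8 | ethyl (E)-2-(4-benzyloxy-3-methoxybenzyl)but-2-enoate | C/C=C(/C(=O)OCC)Cc1ccc(OCc2ccccc2)c(OC)c1 | intermediate
9 | (E)-2-(4-benzyloxy-3-methoxybenzyl)but-2-en-1-ol | C/C=C(/CO)Cc1ccc(OCc2ccccc2)c(OC)c1 | intermediate
10 | (E)-2-(4-benzyloxy-3-methoxybenzyl)but-2-en-1-yl acetate | C/C=C(/COC(C)=O)Cc1ccc(OCc2ccccc2)c(OC)c1 | intermediate
11 | bis(pinacolato)diboron | CC1(C)OB(OC1(C)C)B1OC(C)(C)C(C)(C)O1 | starting material
12 | (Z)-2-[2-(4-benzyloxy-3-methoxybenzyl)but-2-en-1-yl]-4,4,5,5-tetramethyl-1,3,2-dioxaborolane, methyl trans to CH2B | C/C=C(/CB1OC(C)(C)C(C)(C)O1)Cc1ccc(OCc2ccccc2)c(OC)c1 | intermediate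
13 | vanillin | COc1cc(C=O)ccc1O | starting material
14 | ethyl (S)-lactate | CCOC(=O)[C@H](C)O | starting material
15 | ethyl (R)-2-(4-formyl-2-methoxyphenoxy)propanoate | CCOC(=O)[C@@H](C)Oc1ccc(C=O)cc1OC | intermediate
16 | ethyl (R)-2-{4-[(1S,2S)-3-(4-benzyloxy-3-methoxybenzyl)-2-methyl-1-(4,4,5,5-tetramethyl-1,3,2-dioxaborolan-2-yloxy)but-3-en-1-yl]-2-methoxyphenoxy}propanoate, anti (not isolated) | CCOC(=O)[C@@H](C)Oc1ccc([C@@H](OB2OC(C)(C)C(C)(C)O2)[C@@H](C)C(=C)Cc2ccc(OCc3ccccc3)c(OC)c2)cc1OC | intermediate
17 | C1 benzylic cation from 16, C2 configuration retained and carbinol configuration lost (not isolated) | CCOC(=O)[C@@H](C)Oc1ccc([CH+][C@@H](C)C(=C)Cc2ccc(OCc3ccccc3)c(OC)c2)cc1OC | intermediate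
18 | ethyl (R)-2-{4-[(1S,2R)-7-benzyloxy-6-methoxy-2-methyl-3-methylidene-1,2,3,4-tetrahydronaphthalen-1-yl]-2-methoxyphenoxy}propanoate, 1,2-trans | CCOC(=O)[C@@H](C)Oc1ccc([C@H]2c3cc(OCc4ccccc4)c(OC)cc3CC(=C)[C@@H]2C)cc1OC | intermediate
19 | ethyl (R)-2-{4-[(1S,2S,3R)-7-benzyloxy-6-methoxy-2,3-dimethyl-1,2,3,4-tetrahydronaphthalen-1-yl]-2-methoxyphenoxy}propanoate, all-trans | CCOC(=O)[C@@H](C)Oc1ccc([C@H]2c3cc(OCc4ccccc4)c(OC)cc3C[C@@H](C)[C@@H]2C)cc1OC | intermediate
20 | (R)-2-{4-[(1S,2S,3R)-7-benzyloxy-6-methoxy-2,3-dimethyl-1,2,3,4-tetrahydronaphthalen-1-yl]-2-methoxyphenoxy}propanal | O=C[C@@H](C)Oc1ccc([C@H]2c3cc(OCc4ccccc4)c(OC)cc3C[C@@H](C)[C@@H]2C)cc1OC | intermediate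
21 | 4-bromo-2-methoxyphenol | COc1cc(Br)ccc1O | starting material
22 | 1-benzyloxy-4-bromo-2-methoxybenzene | COc1cc(Br)ccc1OCc1ccccc1 | intermediate
23 | (4-benzyloxy-3-methoxyphenyl)lithium (not isolated) | [Li]c1ccc(OCc2ccccc2)c(OC)c1 | intermediate
24 | (4-benzyloxy-3-methoxyphenyl)titanium triisopropoxide (not isolated) | CC(C)O[Ti](OC(C)C)(OC(C)C)c1ccc(OCc2ccccc2)c(OC)c1 | intermediate
25 | (1S,2R)-1-(4-benzyloxy-3-methoxyphenyl)-2-{4-[(1S,2S,3R)-7-benzyloxy-6-methoxy-2,3-dimethyl-1,2,3,4-tetrahydronaphthalen-1-yl]-2-methoxyphenoxy}propan-1-ol, erythro | COc1cc([C@H](O)[C@@H](C)Oc2ccc([C@H]3c4cc(OCc5ccccc5)c(OC)cc4C[C@@H](C)[C@@H]3C)cc2OC)ccc1OCc1ccccc1 | intermediate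
26 | (1S,2R)-1-(4-hydroxy-3-methoxyphenyl)-2-{4-[(1S,2S,3R)-7-hydroxy-6-methoxy-2,3-dimethyl-1,2,3,4-tetrahydronaphthalen-1-yl]-2-methoxyphenoxy}propan-1-ol | COc1cc([C@H](O)[C@@H](C)Oc2ccc([C@H]3c4cc(O)c(OC)cc4C[C@@H](C)[C@@H]3C)cc2OC)ccc1O | target

Total steps: 14. Longest linear sequence: 12 steps from 1 (steps 1–7, 9, 10, 11, 13, 14).

Steps most likely to fail

1. Step 9.
- What may go wrong: the cation may lose the C2 proton. The acid that builds up may move the exocyclic double bond into ring B. Surviving aldehyde may cause oxonia-Cope scrambling. The phosphate and the pinacol borate may deactivate Bi(OTf)3.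
- Fallback (known chemistry only): it sets out from 12 and 15. The phosphoric-acid-catalysed allylboration is run alone, and borate 16 is hydrolysed on work-up to the anti homoallylic alcohol F1, which can be purified and checked for enantiomeric purity.
- Cl3CCN with catalytic DBU converts it into the benzylic trichloroacetimidate F2. Catalytic TMSOTf in CH2Cl2 at −78 °C then starts the intramolecular Friedel–Crafts alkylation.
- Each proton released by ring A is taken up by the nitrogen of the next imidate, so no free strong acid accumulates and the alkene should stay in place. The sequence comes back to the route at 18.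

2. Step 13.
- What may go wrong: chelation by the ether and methoxy oxygens of ring C may erode the Felkin–Anh facial selectivity. The basic aryl-metal species may epimerise Cb in the α-aryloxy aldehyde.
- Fallback: it sets out from 19 and uses chelation instead of suppressing it. MeNH(OMe)·HCl and i-PrMgCl in THF at −20 °C give the Weinreb amide F3, and aryllithium 23 converts it into the α-aryloxy aryl ketone F4.
- Zn(BH4)2 in Et2O at −78 → 0 °C then ties the carbonyl and ether oxygens together and delivers hydride from the side of the Cb hydrogen. This should give the same erythro (Ca S) alcohol, so the sequence comes back to the route at 25.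

3. Step 7.
- What may go wrong: syn–anti interconversion of the π-allyl palladium intermediate would erode the alkene geometry, which translates directly into lost enantiopurity at C2. Palladium may also couple the product boronate with unreacted acetate.
- Fallback: it sets out from 3 and avoids π-allyl intermediates. Bis(pinacolboryl)methane, deprotonated with lithium 2,2,6,6-tetramethylpiperidide in THF at 0 °C, is alkylated by 3 to the geminal bis(boronate) F5.
- A second deprotonation and a boron–Wittig reaction with 7 should give the trisubstituted alkenyl boronate F6, with boron trans to the methyl group.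
- Matteson homologation with chloromethyllithium (BrCH2Cl, n-BuLi, THF, −78 °C → rt) inserts the CH2 group by a 1,2-metalate shift that retains the alkene geometry. The sequence comes back to the route at 12.

Further compounds
F1 | step 9 | ethyl (R)-2-{4-[(1S,2S)-3-(4-benzyloxy-3-methoxybenzyl)-1-hydroxy-2-methylbut-3-en-1-yl]-2-methoxyphenoxy}propanoate | CCOC(=O)[C@@H](C)Oc1ccc([C@@H](O)[C@@H](C)C(=C)Cc2ccc(OCc3ccccc3)c(OC)c2)cc1OC
F2 | step 9 | ethyl (R)-2-{4-[(1S,2S)-3-(4-benzyloxy-3-methoxybenzyl)-2-methyl-1-(2,2,2-trichloroacetimidoyloxy)but-3-en-1-yl]-2-methoxyphenoxy}propanoate | CCOC(=O)[C@@H](C)Oc1ccc([C@@H](OC(=N)C(Cl)(Cl)Cl)[C@@H](C)C(=C)Cc2ccc(OCc3ccccc3)c(OC)c2)cc1OC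
F3 | step 13 | (R)-2-{4-[(1S,2S,3R)-7-benzyloxy-6-methoxy-2,3-dimethyl-1,2,3,4-tetrahydronaphthalen-1-yl]-2-methoxyphenoxy}-N-methoxy-N-methylpropanamide | CON(C)C(=O)[C@@H](C)Oc1ccc([C@H]2c3cc(OCc4ccccc4)c(OC)cc3C[C@@H](C)[C@@H]2C)cc1OC
F4 | step 13 | (R)-1-(4-benzyloxy-3-methoxyphenyl)-2-{4-[(1S,2S,3R)-7-benzyloxy-6-methoxy-2,3-dimethyl-1,2,3,4-tetrahydronaphthalen-1-yl]-2-methoxyphenoxy}propan-1-one | COc1cc(C(=O)[C@@H](C)Oc2ccc([C@H]3c4cc(OCc5ccccc5)c(OC)cc4C[C@@H](C)[C@@H]3C)cc2OC)ccc1OCc1ccccc1
F5 | step 7 | 2,2'-[2-(4-benzyloxy-3-methoxyphenyl)ethane-1,1-diyl]bis(4,4,5,5-tetramethyl-1,3,2-dioxaborolane) | COc1cc(CC(B2OC(C)(C)C(C)(C)O2)B2OC(C)(C)C(C)(C)O2)ccc1OCc1ccccc1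
F6 | step 7 | (Z)-2-[1-(4-benzyloxy-3-methoxyphenyl)but-2-en-2-yl]-4,4,5,5-tetramethyl-1,3,2-dioxaborolane | C/C=C(/B1OC(C)(C)C(C)(C)O1)Cc1ccc(OCc2ccccc2)c(OC)c1
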